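**Plan**

- Ring A alternates three oxygen-bearing carbons (C1, C3, C5) with three carbon-substituted ones (C2 and C6 carry the arms, C4 the hexanoyl group). A 3-alkoxycyclobutenone and an ynol ether together hold this 1,3,5-oxygen pattern, so ring A can be built from them.
- Retrosynthesis: the hexanoyl C4–C(=O) bond and the O-protecting groups go first. Ring A is then cut at C1–C2 and C3–C4 (C1–C6 is re-formed pericyclically), giving a 4-(arm)-3-benzyloxycyclobutenone and an (arm)-substituted triisopropylsiloxyalkyne.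
- Both halves go back to one aldehyde, and that to the bond between C2 of ring B and the arm carbon, made by Michael addition of syncarpic acid to (E)-4-methylpent-2-enal.
- Forward: ring B is bought intact and the arm is attached. The aldehyde is split into alkyne → siloxyalkyne and acid → ketene → cyclobutenone. Ring A is then closed (the only ring formed), followed by desilylation, C-acylation and hydrogenolysis.
- Stereochemistry: both (R) centres come from the one amine-catalysed Michael step (catalyst control). They are not enolisable afterwards, and ring B stays an enol ether until the last, neutral step.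

Key step: step 9

Assumption: syncarpic acid 1 is treated as a purchasable material.
Abbreviation: "protected arm" means the (1R)-1-[2-(benzyloxy)-3,3,5,5-tetramethyl-4,6-dioxocyclohex-1-en-1-yl]-2-methylpropyl group.

**Route**

Step 1
Reactants: 1 syncarpic acid; 2 (E)-4-methylpent-2-enal
Product: 4 lactol (4S)-2-hydroxy-6,6,8,8-tetramethyl-4-(propan-2-yl)-3,4-dihydro-2H-chromene-5,7(6H,8H)-dione (both C2 epimers), via open-chain Michael adduct 3 (not isolated)
Conditions: (S)-2-[diphenyl(trimethylsilyloxy)methyl]pyrrolidine (20 mol%), CH2Cl2, 0 °C → rt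
Reagents that add atoms: none
Why: The amine condenses with 2 to an (E)-iminium ion whose face syn to the diphenyl(siloxy)methyl group is blocked, so the enol of 1 should add to the β-carbon from the open face and set the (S) centre under catalyst control, after which the adduct closes to the lactol (organocatalytic Michael addition of a cyclic 1,3-dione to an enal).

Step 2
Reactants: 4 lactol
Product: 5 (3S)-3-[2-(benzyloxy)-3,3,5,5-tetramethyl-4,6-dioxocyclohex-1-en-1-yl]-4-methylpentanal
Conditions: BnBr, Cs2CO3, DMF, 0 °C → rt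
Reagents that add atoms: benzyl bromide, BrCc1ccccc1
Why: Carbonate opens the lactol to the delocalised enolate of the vinylogous acid, which is benzylated on oxygen (Williamson-type O-alkylation) because carbon 2 of ring B is already fully substituted and the two enolate oxygens are equivalent; the enol ether also removes the leaving group needed for a retro-Michael reaction at the stereocentre.

Step 3
Reactants: 5 aldehyde
Product: 7 3-(benzyloxy)-4,4,6,6-tetramethyl-2-[(3R)-4-methylpent-1-yn-3-yl]cyclohex-2-ene-1,5-dione, via alkenyl nonaflate 6 (not isolated)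
Conditions: C4F9SO2F, phosphazene base P2-Et (EtN=P(NMe2)2–N=P(NMe2)3, 2.5 equiv), DMF, −20 °C → rt
Reagents that add atoms: none
Why: The phosphazene base generates the aldehyde enolate, which is sulfonylated on oxygen to alkenyl nonaflate 6 and then loses nonaflate under the same base to the terminal alkyne (one-pot conversion of an enolisable aldehyde into an alkyne through its alkenyl nonaflate), the ketone and enol ether of ring B having no α-hydrogen and the base being too weak to remove the propargylic hydrogen at the stereocentre.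

Step 4
Reactants: 7 alkyne
Product: 10 3-(benzyloxy)-4,4,6,6-tetramethyl-2-{(3R)-4-methyl-1-[(triisopropylsilyl)oxy]pent-1-yn-3-yl}cyclohex-2-ene-1,5-dione, via lithium acetylide 8 (not isolated), via lithium ynolate 9 (not isolated)
Conditions: LiN(SiMe3)2, THF, −78 °C; t-BuOOLi (from t-BuOOH and LiN(SiMe3)2), −78 → 0 °C; i-Pr3SiOTf, −78 °C
Reagents that add atoms: tert-butyl hydroperoxide, CC(C)(C)OO; triisopropylsilyl trifluoromethanesulfonate, CC(C)[Si](C(C)C)(C(C)C)OS(=O)(=O)C(F)(F)F
Why: Deprotonation gives acetylide 8, whose attack on the peroxide oxygen of t-BuOOLi gives ynolate 9, and the bulky silyl triflate traps 9 on oxygen (oxidation of a lithium acetylide to an ynolate followed by O-silylation), the amide base being too hindered to add to the ring B carbonyls.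

Step 5
Reactants: 5 aldehyde
Product: 11 (3S)-3-[2-(benzyloxy)-3,3,5,5-tetramethyl-4,6-dioxocyclohex-1-en-1-yl]-4-methylpentanoic acid
Conditions: NaClO2, NaH2PO4, 2-methyl-2-butene, t-BuOH/H2O, 0 °C → rt
Reagents that add atoms: sodium chlorite (NaClO2), [Na+].[O-]Cl=O
Why: Chlorous acid oxidises the aldehyde to the acid under buffered conditions with an alkene scavenger for hypochlorite (Pinnick oxidation), which leaves the enol ether and the β-stereocentre untouched.

Step 6
Reactants: 12 benzyl alcohol; 13 trichloroethylene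
Product: 14 benzyl (E)-1,2-dichlorovinyl ether
Conditions: KH, THF, 0 °C; then 13, −50 °C → rt
Reagents that add atoms: none
Why: Potassium benzyloxide adds to dichloroacetylene formed in situ from 13 by dehydrochlorination, giving the (E)-1,2-dichlorovinyl ether (addition–elimination route to dichloroenol ethers).

Step 7
Reactants: 14 benzyl (E)-1,2-dichlorovinyl ether
Product: 16 benzyloxyacetylene (benzyl ethynyl ether), via lithium benzyloxyacetylide 15 (not isolated)
Conditions: n-BuLi (2.2 equiv), Et2O, −78 → −40 °C; H2O quench at −78 °C; solution kept at or below 0 °C and used at once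
Reagents that add atoms: none
Why: Butyllithium removes the vinylic hydrogen and chloride to give the chloroalkynyl ether and then exchanges chlorine for lithium to give acetylide 15, which is protonated cold (alkynyl ether synthesis from a dichloroenol ether); the product is used below room temperature because benzyl alkynyl ethers rearrange on warming.

Step 8
Reactants: 11 acid; 16 benzyloxyacetylene
Product: 19 3-(benzyloxy)-4-(protected arm)cyclobut-2-en-1-one (both C4 epimers), via acid chloride 17 (not isolated), via ketene 18 (not isolated)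
Conditions: 1-chloro-N,N,2-trimethylprop-1-en-1-amine (1.05 equiv), CH2Cl2, 0 °C → rt; then 16 (3 equiv), Et3N (slow addition), 0 °C → rt
Reagents that add atoms: none
Why: The α-chloroenamine turns the acid into chloride 17 without releasing acid, triethylamine dehydrochlorinates 17 to aldoketene 18, and 16 adds to it in a [2+2] cycloaddition in which its nucleophilic CH carbon bonds to the ketene carbonyl carbon (ketene–alkoxyalkyne cycloaddition to a 3-alkoxycyclobutenone); the new ring stereocentre C4 forms as both epimers, which is of no consequence since it becomes aromatic in step 9.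

Step 9
Reactants: 19 cyclobutenone; 10 siloxyalkyne
Product: 24 3-(benzyloxy)-2,6-bis(protected arm)-5-[(triisopropylsilyl)oxy]phenol, via vinylketene 20 (not isolated), via vinylcyclobutenone 21 (not isolated), via dienylketene 22 (not isolated), via cyclohexadienone 23 (not isolated)
Conditions: 10 (1.2 equiv), degassed toluene (ca. 0.3 M), 100 °C, sealed tube
Reagents that add atoms: none
Why: Heating opens 19 by a conrotatory four-electron electrocyclic reaction to vinylketene 20 (the protected arm turning outward), whose carbonyl carbon is attacked by the nucleophilic, arm-bearing carbon of 10 while its unsubstituted α-carbon bonds to the siloxy-bearing carbon, so that the [2+2] adduct 21 forms; 21 opens again to dienylketene 22, which closes to cyclohexadienone 23 and tautomerises to phenol 24. The closest known reaction is the Danheiser benzannulation of cyclobutenones with siloxyalkynes and alkoxyalkynes, used here with a branched substituent on each partner. Ring A is closed by a thermal disrotatory six-electron electrocyclisation of 22 that re-forms the C1–C6 bond, after the cycloaddition has made the two new bonds C1–C2 and C3–C4. No new stereocentre survives: the sp3 ring carbons of 19, 21 and 23 all become aromatic, and the two arm centres carry no acidic hydrogen and meet neither acid nor base, so both should stay (R). The step needs one regiochemistry, and the polarity of the ketene (electrophilic at the carbonyl carbon) and of the ynol ether (nucleophilic at the carbon remote from oxygen) secures it, placing the new OH between the two arms and the only ring CH between the siloxy and benzyloxy carbons. Outward rotation of the arm in 20 also keeps its methine hydrogen away from the ketene and so should suppress a 1,5-hydrogen shift, and a small excess of 10 should favour capture of 20 over its dimerisation.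

Step 10
Reactants: 24 phenol
Product: 25 5-(benzyloxy)-2,4-bis(protected arm)benzene-1,3-diol
Conditions: n-Bu4NF, AcOH, THF, 0 °C
Reagents that add atoms: none
Why: Fluoride cleaves the aryl silyl ether (desilylation) while acetic acid buffers the phenoxide, and the benzyl ethers are inert to fluoride.

Step 11
Reactants: 25 diol; 26 hexanoyl chloride
Product: 27 1-[2-(benzyloxy)-4,6-dihydroxy-3,5-bis(protected arm)phenyl]hexan-1-one
Conditions: TiCl4 (2.5 equiv), CH2Cl2, −78 °C; then 26 (1.3 equiv), −78 → −20 °C
Reagents that add atoms: none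
Why: The titanium phenoxide of the free hydroxyl next to the only unsubstituted ring carbon directs the acylium ion to that carbon, which is activated by three oxygen substituents (Friedel–Crafts acylation of a phloroglucinol derivative), and the low temperature should spare the benzyl ethers and the benzylic stereocentres.

Step 12
Reactants: 27 ketone
Product: 28 myrtucommulone F
Conditions: H2 (1 atm), Pd/C (10 wt% palladium on carbon), EtOAc, rt
Reagents that add atoms: none
Why: Hydrogenolysis over palladium on carbon cleaves the aryl benzyl ether and the two vinylogous benzyl esters under neutral conditions (catalytic debenzylation), so the free enols of ring B appear only in the final compound and neither acid nor base is present to close a pyran ring or to epimerise the benzylic centres.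

**Compound list**

1 | syncarpic acid (2,2,4,4-tetramethylcyclohexane-1,3,5-trione) | CC1(C)C(=O)CC(=O)C(C)(C)C1=O | starting material
2 | (E)-4-methylpent-2-enal | CC(C)/C=C/C=O | starting material
3 | (3S)-3-(2-hydroxy-3,3,5,5-tetramethyl-4,6-dioxocyclohex-1-en-1-yl)-4-methylpentanal (open-chain Michael adduct) | O=CC[C@@H](C(C)C)C1=C(O)C(C)(C)C(=O)C(C)(C)C1=O | intermediate
4 | (4S)-2-hydroxy-6,6,8,8-tetramethyl-4-(propan-2-yl)-3,4-dihydro-2H-chromene-5,7(6H,8H)-dione (lactol, both C2 epimers) | OC1C[C@@H](C(C)C)C2=C(O1)C(C)(C)C(=O)C(C)(C)C2=O | intermediate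
5 | (3S)-3-[2-(benzyloxy)-3,3,5,5-tetramethyl-4,6-dioxocyclohex-1-en-1-yl]-4-methylpentanal | O=CC[C@@H](C(C)C)C1=C(OCc2ccccc2)C(C)(C)C(=O)C(C)(C)C1=O | intermediate
6 | (3R)-3-[2-(benzyloxy)-3,3,5,5-tetramethyl-4,6-dioxocyclohex-1-en-1-yl]-4-methylpent-1-en-1-yl nonafluorobutane-1-sulfonate (E/Z mixture) | FC(F)(F)C(F)(F)C(F)(F)C(F)(F)S(=O)(=O)OC=C[C@@H](C(C)C)C1=C(OCc2ccccc2)C(C)(C)C(=O)C(C)(C)C1=O | intermediate
7 | 3-(benzyloxy)-4,4,6,6-tetramethyl-2-[(3R)-4-methylpent-1-yn-3-yl]cyclohex-2-ene-1,5-dione | C#C[C@@H](C(C)C)C1=C(OCc2ccccc2)C(C)(C)C(=O)C(C)(C)C1=O | intermediate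
8 | lithium acetylide of 7 | [Li]C#C[C@@H](C(C)C)C1=C(OCc2ccccc2)C(C)(C)C(=O)C(C)(C)C1=O | intermediate
9 | lithium (3R)-3-[2-(benzyloxy)-3,3,5,5-tetramethyl-4,6-dioxocyclohex-1-en-1-yl]-4-methylpent-1-yn-1-olate (ynolate) | [Li]OC#C[C@@H](C(C)C)C1=C(OCc2ccccc2)C(C)(C)C(=O)C(C)(C)C1=O | intermediate
10 | 3-(benzyloxy)-4,4,6,6-tetramethyl-2-{(3R)-4-methyl-1-[(triisopropylsilyl)oxy]pent-1-yn-3-yl}cyclohex-2-ene-1,5-dione | CC(C)[Si](C(C)C)(C(C)C)OC#C[C@@H](C(C)C)C1=C(OCc2ccccc2)C(C)(C)C(=O)C(C)(C)C1=O | intermediate
11 | (3S)-3-[2-(benzyloxy)-3,3,5,5-tetramethyl-4,6-dioxocyclohex-1-en-1-yl]-4-methylpentanoic acid | OC(=O)C[C@@H](C(C)C)C1=C(OCc2ccccc2)C(C)(C)C(=O)C(C)(C)C1=O | intermediate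
12 | benzyl alcohol | OCc1ccccc1 | starting material
13 | trichloroethylene | ClC=C(Cl)Cl | starting material
14 | benzyl (E)-1,2-dichlorovinyl ether | Cl/C=C(/Cl)OCc1ccccc1 | intermediate
15 | lithium (benzyloxy)acetylide | [Li]C#COCc1ccccc1 | intermediate
16 | benzyloxyacetylene (benzyl ethynyl ether) | C#COCc1ccccc1 | intermediate
17 | (3S)-3-[2-(benzyloxy)-3,3,5,5-tetramethyl-4,6-dioxocyclohex-1-en-1-yl]-4-methylpentanoyl chloride | ClC(=O)C[C@@H](C(C)C)C1=C(OCc2ccccc2)C(C)(C)C(=O)C(C)(C)C1=O | intermediate
18 | (3R)-3-[2-(benzyloxy)-3,3,5,5-tetramethyl-4,6-dioxocyclohex-1-en-1-yl]-4-methylpent-1-en-1-one (aldoketene) | O=C=C[C@@H](C(C)C)C1=C(OCc2ccccc2)C(C)(C)C(=O)C(C)(C)C1=O | intermediate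
19 | 3-(benzyloxy)-4-(protected arm)cyclobut-2-en-1-one (both C4 epimers) | O=C1C=C(OCc2ccccc2)C1[C@H](C3=C(OCc4ccccc4)C(C)(C)C(=O)C(C)(C)C3=O)C(C)C | intermediate
20 | 3-(benzyloxy)-4-(protected arm)buta-1,3-dien-1-one (vinylketene, arm trans to C2) | O=C=C/C(OCc1ccccc1)=C/[C@H](C2=C(OCc3ccccc3)C(C)(C)C(=O)C(C)(C)C2=O)C(C)C | intermediate
21 | 4-[1-(benzyloxy)-2-(protected arm)ethenyl]-2-(protected arm)-3-[(triisopropylsilyl)oxy]cyclobut-2-en-1-one (ring C4 epimers) | O=C1C([C@H](C2=C(OCc3ccccc3)C(C)(C)C(=O)C(C)(C)C2=O)C(C)C)=C(O[Si](C(C)C)(C(C)C)C(C)C)C1/C(OCc4ccccc4)=C/[C@H](C5=C(OCc6ccccc6)C(C)(C)C(=O)C(C)(C)C5=O)C(C)C | intermediate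
22 | 5-(benzyloxy)-2,6-bis(protected arm)-3-[(triisopropylsilyl)oxy]hexa-1,3,5-trien-1-one (dienylketene, ketene and vinyl cis on C3=C4) | O=C=C([C@H](C1=C(OCc2ccccc2)C(C)(C)C(=O)C(C)(C)C1=O)C(C)C)/C(O[Si](C(C)C)(C(C)C)C(C)C)=C\C(OCc3ccccc3)=C\[C@H](C4=C(OCc5ccccc5)C(C)(C)C(=O)C(C)(C)C4=O)C(C)C | intermediate
23 | 5-(benzyloxy)-2,6-bis(protected arm)-3-[(triisopropylsilyl)oxy]cyclohexa-2,4-dien-1-one (C6 epimers) | O=C1C([C@H](C2=C(OCc3ccccc3)C(C)(C)C(=O)C(C)(C)C2=O)C(C)C)=C(O[Si](C(C)C)(C(C)C)C(C)C)C=C(OCc4ccccc4)C1[C@H](C5=C(OCc6ccccc6)C(C)(C)C(=O)C(C)(C)C5=O)C(C)C | intermediate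
24 | 3-(benzyloxy)-2,6-bis(protected arm)-5-[(triisopropylsilyl)oxy]phenol | Oc1c([C@H](C2=C(OCc3ccccc3)C(C)(C)C(=O)C(C)(C)C2=O)C(C)C)c(O[Si](C(C)C)(C(C)C)C(C)C)cc(OCc4ccccc4)c1[C@H](C5=C(OCc6ccccc6)C(C)(C)C(=O)C(C)(C)C5=O)C(C)C | intermediate
25 | 5-(benzyloxy)-2,4-bis(protected arm)benzene-1,3-diol | Oc1c([C@H](C2=C(OCc3ccccc3)C(C)(C)C(=O)C(C)(C)C2=O)C(C)C)c(O)cc(OCc4ccccc4)c1[C@H](C5=C(OCc6ccccc6)C(C)(C)C(=O)C(C)(C)C5=O)C(C)C | intermediate
26 | hexanoyl chloride | CCCCCC(Cl)=O | starting material
27 | 1-[2-(benzyloxy)-4,6-dihydroxy-3,5-bis(protected arm)phenyl]hexan-1-one | CCCCCC(=O)c1c(O)c([C@H](C2=C(OCc3ccccc3)C(C)(C)C(=O)C(C)(C)C2=O)C(C)C)c(O)c([C@H](C4=C(OCc5ccccc5)C(C)(C)C(=O)C(C)(C)C4=O)C(C)C)c1OCc6ccccc6 | intermediate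
28 | myrtucommulone F, (R,R) at the two arm carbons | CCCCCC(=O)c1c(O)c([C@H](C2=C(O)C(C)(C)C(=O)C(C)(C)C2=O)C(C)C)c(O)c([C@H](C2=C(O)C(C)(C)C(=O)C(C)(C)C2=O)C(C)C)c1O | target

**Step count**

Total: 12 steps. Longest linear sequence: 8 steps (1, 2, 3, 4, 9, 10, 11, 12, or equally 1, 2, 5, 8, 9, 10, 11, 12).

**Steps most likely to fail**

Step 9 (ring A formation). Capture of vinylketene 20 by the branched alkyne 10 may be slower than dimerisation of the ketene or the thermal silyl shift of 10 to a silylketene, so that ring A does not form. The fallback makes the crowded C–C bond first, at low temperature, and runs the benzannulation with an unhindered alkyne. It sets out from acid 11 and siloxyalkyne 10. Ketene 18, generated from 11 through 17 as in step 8, is trapped at 0 °C by 10 in a [2+2] cycloaddition, giving 2,4-bis(protected arm)-3-[(triisopropylsilyl)oxy]cyclobut-2-en-1-one F1. F1 is irradiated (350 nm, toluene, rt) with an excess of 16, the excess 16 is removed, and the solution is warmed to 80 °C to complete the closure to 5-(benzyloxy)-2,4-bis(protected arm)-3-[(triisopropylsilyl)oxy]phenol F2. Treatment with n-Bu4NF/AcOH removes the silyl group and the route is rejoined at diol 25.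

Step 3 (aldehyde to alkyne). The alkenyl nonaflate may not eliminate cleanly, the aldehyde may self-condense under the strong base, or the alkyne may isomerise to the allene, which would erase the stereocentre. The fallback separates sulfonylation from elimination and uses a lithium amide for the second stage. It sets out from aldehyde 5: the enolate formed with KN(SiMe3)2 at −78 °C is trapped with PhNTf2 as the isolated (3R)-3-[2-(benzyloxy)-3,3,5,5-tetramethyl-4,6-dioxocyclohex-1-en-1-yl]-4-methylpent-1-en-1-yl trifluoromethanesulfonate F3. LiN(i-Pr)2 (2.2 equiv, THF, −78 °C) then eliminates triflate and leaves the product as acetylide 8, which cannot isomerise; protonation returns the route at alkyne 7.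

Step 11 (C-acylation). The Lewis acid may strip benzyl groups and let a freed phenol close a pyran ring onto ring B, may acylate oxygen instead of carbon, or may open the arm–ring A bond reversibly and erode the configuration. The fallback avoids acid altogether and sets out from diol 25. Ortho-formylation with MgCl2, Et3N and paraformaldehyde (MeCN, reflux) gives 2-(benzyloxy)-4,6-dihydroxy-3,5-bis(protected arm)benzaldehyde F4. Pentylmagnesium bromide (excess, THF, −78 °C) gives 1-[2-(benzyloxy)-4,6-dihydroxy-3,5-bis(protected arm)phenyl]hexan-1-ol F5 (both carbinol epimers). MnO2 (CH2Cl2, rt) oxidises F5 to the ketone, and the route is rejoined at 27.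

**Further compounds**

F1 | step 9 | 2,4-bis(protected arm)-3-[(triisopropylsilyl)oxy]cyclobut-2-en-1-one (both C4 epimers) | O=C1C([C@H](C2=C(OCc3ccccc3)C(C)(C)C(=O)C(C)(C)C2=O)C(C)C)=C(O[Si](C(C)C)(C(C)C)C(C)C)C1[C@H](C4=C(OCc5ccccc5)C(C)(C)C(=O)C(C)(C)C4=O)C(C)C
F2 | step 9 | 5-(benzyloxy)-2,4-bis(protected arm)-3-[(triisopropylsilyl)oxy]phenol | Oc1cc(OCc2ccccc2)c([C@H](C3=C(OCc4ccccc4)C(C)(C)C(=O)C(C)(C)C3=O)C(C)C)c(O[Si](C(C)C)(C(C)C)C(C)C)c1[C@H](C5=C(OCc6ccccc6)C(C)(C)C(=O)C(C)(C)C5=O)C(C)C
F3 | step 3 | (3R)-3-[2-(benzyloxy)-3,3,5,5-tetramethyl-4,6-dioxocyclohex-1-en-1-yl]-4-methylpent-1-en-1-yl trifluoromethanesulfonate (E/Z mixture) | FC(F)(F)S(=O)(=O)OC=C[C@@H](C(C)C)C1=C(OCc2ccccc2)C(C)(C)C(=O)C(C)(C)C1=O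
F4 | step 11 | 2-(benzyloxy)-4,6-dihydroxy-3,5-bis(protected arm)benzaldehyde | O=Cc1c(O)c([C@H](C2=C(OCc3ccccc3)C(C)(C)C(=O)C(C)(C)C2=O)C(C)C)c(O)c([C@H](C4=C(OCc5ccccc5)C(C)(C)C(=O)C(C)(C)C4=O)C(C)C)c1OCc6ccccc6
F5 | step 11 | 1-[2-(benzyloxy)-4,6-dihydroxy-3,5-bis(protected arm)phenyl]hexan-1-ol (both carbinol epimers) | CCCCCC(O)c1c(O)c([C@H](C2=C(OCc3ccccc3)C(C)(C)C(=O)C(C)(C)C2=O)C(C)C)c(O)c([C@H](C4=C(OCc5ccccc5)C(C)(C)C(=O)C(C)(C)C4=O)C(C)C)c1OCc6ccccc6
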